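The route closes ring B last, by disconnecting C2'–C3' and C5'–C6'. In ring B, C2'–C1'–C6' with the bridge CH2 is a substituted malonyl unit, and C3'(CH3)–C4'(OCH3)–C5'(isobutyryl) is the methyl enol ether of an ethyl isopropyl 1,3-diketone. A [3+3] double C-acylation of the corresponding 3-methoxy-1-silyloxy diene by a malonyl dichloride therefore closes ring B in one operation, already aromatic, with its only O-methyl group and its isobutyryl group in place. The dichloride is the fully benzylated ring C–ring A dimer carrying a CH2CH(COCl)2 arm on C5 of ring C; it is assembled by classical quinone-methide bridging, benzylation and malonate alkylation.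

Key step: step 16

Assumptions: (R)-2-methylbutanoic acid is bought as the single enantiomer; diene 25 is drawn as its 3Z,5E isomer, but both double bonds end in the arene, so any mixture of geometrical isomers would be used as such.

Step 1
Reactants: 1 2,4,6-trihydroxytoluene
Product: 2 1-(2,4,6-trihydroxy-3-methylphenyl)ethan-1-one
Conditions: AcCl (1.05 equiv), AlCl3 (3.5 equiv), CH2Cl2–MeNO2, 0 °C → rt; aq. HCl
Reagents that add atoms: acetyl chloride, CC(=O)Cl
Why: Friedel–Crafts C-acylation of the trihydroxyarene at its only kind of free ring position should stop after one acyl group, because the first ketone deactivates the ring.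

Step 2
Reactants: 2 1-(2,4,6-trihydroxy-3-methylphenyl)ethan-1-one
Product: 3 1-[4,6-bis(benzyloxy)-2-hydroxy-3-methylphenyl]ethan-1-one
Conditions: BnBr (2.1 equiv), K2CO3 (2.2 equiv), acetone, reflux; chromatography
Reagents that add atoms: benzyl bromide, BrCc1ccccc1
Why: Williamson etherification should take the para hydroxyl first and then the ortho hydroxyl next to the ring hydrogen, because the hydroxyl wedged between the C-methyl and the acetyl group is the most hindered and stays locked in the hydrogen bond to the carbonyl; any 2,4-dibenzyl isomer would be removed at this stage.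

Step 3
Reactants: 3 1-[4,6-bis(benzyloxy)-2-hydroxy-3-methylphenyl]ethan-1-one
Product: 4 1-[4,6-bis(benzyloxy)-2-methoxy-3-methylphenyl]ethan-1-one
Conditions: MeI (3 equiv), K2CO3, DMF, 40 °C
Reagents that add atoms: iodomethane, CI
Why: Williamson O-methylation of the last, chelated phenol fixes the methoxy group between the acetyl and the C-methyl group, the place it holds in ring A.

Step 4
Reactants: 4 1-[4,6-bis(benzyloxy)-2-methoxy-3-methylphenyl]ethan-1-one
Product: 5 1-(4,6-dihydroxy-2-methoxy-3-methylphenyl)ethan-1-one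
Conditions: H2 (1 atm), 10% Pd/C, EtOAc–MeOH, rt
Reagents that add atoms: none
Why: Catalytic hydrogenolysis of the two benzyl ethers frees the phenols needed for the bridging step and should leave the aryl ketone and the methyl ether untouched.

Step 5
Reactants: 5 1-(4,6-dihydroxy-2-methoxy-3-methylphenyl)ethan-1-one
Product: 6 1-[3-[(dimethylamino)methyl]-2,4-dihydroxy-6-methoxy-5-methylphenyl]ethan-1-one
Conditions: 37% aq. CH2O (1.05 equiv), 40% aq. Me2NH (1.1 equiv), EtOH, 0 °C → rt
Reagents that add atoms: formaldehyde, C=O; dimethylamine, CNC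
Why: The phenolic Mannich reaction can only occur at the single unsubstituted ring carbon, which lies between two hydroxyls, and installs the future bridge carbon as an aminomethyl group.

Step 6
Reactants: 7 (2R)-2-methylbutanoic acid; 8 phloroglucinol
Product: 10 (2R)-2-methyl-1-(2,4,6-trihydroxyphenyl)butan-1-one, via (2R)-2-methylbutanoyl chloride 9 (not isolated)
Conditions: (COCl)2 (1.0 equiv), DMF (cat.), CH2Cl2, 0 °C → rt; then 8 (1.2 equiv), AlCl3 (3.5 equiv), CH2Cl2–MeNO2, 0 °C → rt; aq. HCl
Reagents that add atoms: none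
Why: Acid chloride formation followed by Friedel–Crafts acylation of phloroglucinol at or below room temperature should give the monoacyl compound with the (R) centre, which is carried in from 7, intact, since neither stage needs conditions that enolise it.

Step 7
Reactants: 6 1-[3-[(dimethylamino)methyl]-2,4-dihydroxy-6-methoxy-5-methylphenyl]ethan-1-one; 10 (2R)-2-methyl-1-(2,4,6-trihydroxyphenyl)butan-1-one
Product: 12 (2R)-1-[3-[(3-acetyl-2,6-dihydroxy-4-methoxy-5-methylphenyl)methyl]-2,4,6-trihydroxyphenyl]-2-methylbutan-1-one, via ring A ortho-quinone methide 11 (not isolated)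
Conditions: 10 (3 equiv), 1,4-dioxane, 100 °C, N2 stream
Reagents that add atoms: none
Why: Thermal loss of dimethylamine from the Mannich base gives the quinone methide, which is trapped at C3 of the acylphloroglucinol in a Michael-type Friedel–Crafts alkylation, while the excess of 10 holds back double alkylation and the stereocentre is not touched.

Step 8
Reactants: 12 free-phenol ring C–ring A dimer
Product: 13 (2R)-1-[3-[[3-acetyl-2,6-bis(benzyloxy)-4-methoxy-5-methylphenyl]methyl]-2,4,6-tris(benzyloxy)phenyl]-2-methylbutan-1-one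
Conditions: BnBr (7 equiv), K2CO3 (8 equiv), DMF, 45 °C
Reagents that add atoms: benzyl bromide, BrCc1ccccc1
Why: Fivefold Williamson etherification in a dipolar aprotic solvent should alkylate the phenoxides on oxygen, and carbonate is too weak a base to enolise the twisted, di-ortho-substituted ketone that carries the stereocentre.

Step 9
Reactants: 13 pentabenzyl ring C–ring A dimer
Product: 14 (2R)-1-[3-[[3-acetyl-2,6-bis(benzyloxy)-4-methoxy-5-methylphenyl]methyl]-2,4,6-tris(benzyloxy)-5-(chloromethyl)phenyl]-2-methylbutan-1-one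
Conditions: MOMCl (5 equiv), ZnCl2 (10 mol%), CH2Cl2, 0 °C → rt; crude used at once
Reagents that add atoms: chloromethyl methyl ether, COCCl
Why: Blanc-type chloromethylation can only strike C5 of ring C, the one unsubstituted carbon of the two oxygenated rings, which is activated by two ortho and one para benzyloxy group, and the mild zinc catalyst at low temperature should spare the benzyl ethers.

Step 10
Reactants: 14 chloromethyl compound; 15 diallyl malonate
Product: 17 diallyl 2-[[3-[[3-acetyl-2,6-bis(benzyloxy)-4-methoxy-5-methylphenyl]methyl]-2,4,6-tris(benzyloxy)-5-[(2R)-2-methylbutanoyl]phenyl]methyl]propanedioate, via sodium enolate of diallyl malonate 16 (not isolated)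
Conditions: 15 (2.0 equiv), NaH (1.8 equiv), THF–DMF, 0 °C; then 14, 0 °C → rt
Reagents that add atoms: none
Why: Malonic ester alkylation by the reactive benzylic chloride should be clean, the excess of malonate over hydride leaves the weakly basic enolate as the only base so that the ketone centre is not epimerised, and allyl esters are chosen because they can later be removed without the acid that cleaves benzyl ethers flanking aryl ketones.

Step 11
Reactants: 17 diallyl malonate of the ring C–ring A unit
Product: 18 2-[[3-[[3-acetyl-2,6-bis(benzyloxy)-4-methoxy-5-methylphenyl]methyl]-2,4,6-tris(benzyloxy)-5-[(2R)-2-methylbutanoyl]phenyl]methyl]propanedioic acid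
Conditions: Pd(PPh3)4 (5 mol%), morpholine (10 equiv), THF, rt; cold aq. KHSO4
Reagents that add atoms: none
Why: Tsuji–Trost allyl transfer to morpholine releases both carboxylic acids under neutral conditions at room temperature, where a monosubstituted malonic acid does not decarboxylate and benzyl ethers, ketones and the stereocentre are inert.

Step 12
Reactants: 18 malonic acid of the ring C–ring A unit
Product: 19 2-[[3-[[3-acetyl-2,6-bis(benzyloxy)-4-methoxy-5-methylphenyl]methyl]-2,4,6-tris(benzyloxy)-5-[(2R)-2-methylbutanoyl]phenyl]methyl]propanedioyl dichloride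
Conditions: (COCl)2 (3 equiv), DMF (cat.), CH2Cl2, 0 °C → rt; evaporate, use at once
Reagents that add atoms: oxalyl chloride, O=C(Cl)C(=O)Cl
Why: Acid chloride formation with oxalyl chloride under DMF catalysis gives only gaseous by-products, and keeping the dichloride cold, free of Lewis acid and short-lived should prevent the ortho benzyloxy groups from lactonising onto it.

Step 13
Reactants: 20 but-1-yne; 21 N-methoxy-N,2-dimethylpropanamide
Product: 23 2-methylhept-4-yn-3-one, via lithium but-1-yn-1-ide 22 (not isolated)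
Conditions: 20 (1.2 equiv), n-BuLi (1.0 equiv), THF, −78 °C; then 21, −78 → 0 °C; aq. NH4Cl
Reagents that add atoms: none
Why: Weinreb ketone synthesis with the lithium acetylide stops at the ynone and places the future C4' oxygen site at the alkyne carbon next to the ethyl group without ambiguity.

Step 14
Reactants: 23 2-methylhept-4-yn-3-one
Product: 24 (4E)-5-methoxy-2-methylhept-4-en-3-one
Conditions: MeOH, NaOMe (10 mol%), 0 °C → rt
Reagents that add atoms: methanol, CO
Why: Base-catalysed conjugate addition of methanol to the ynone puts the methoxy group on C5 only, which O-methylation of the unsymmetrical diketone could not guarantee, and should settle on the more stable E enol ether.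

Step 15
Reactants: 24 (4E)-5-methoxy-2-methylhept-4-en-3-one
Product: 25 (3Z,5E)-5-methoxy-2-methyl-3-(trimethylsilyloxy)hepta-3,5-diene
Conditions: TMSOTf (1.2 equiv), Et3N (1.5 equiv), Et2O, 0 °C → rt; pentane, filtration, bulb-to-bulb distillation
Reagents that add atoms: trimethylsilyl trifluoromethanesulfonate, C[Si](C)(C)OS(=O)(=O)C(F)(F)F
Why: Soft enolisation of the vinylogous ester (the method behind Danishefsky-type dienes) silylates the carbonyl oxygen, after which triethylamine should remove a C6 methylene proton and not the hindered isopropyl methine, giving the linearly conjugated silyl dienol ether.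

Step 16
Reactants: 19 malonyl dichloride of the ring C–ring A unit; 25 (3Z,5E)-5-methoxy-2-methyl-3-(trimethylsilyloxy)hepta-3,5-diene
Product: 27 (2R)-1-[3-[[3-acetyl-2,6-bis(benzyloxy)-4-methoxy-5-methylphenyl]methyl]-2,4,6-tris(benzyloxy)-5-[[2,6-dihydroxy-4-methoxy-3-methyl-5-(2-methylpropanoyl)phenyl]methyl]phenyl]-2-methylbutan-1-one, via open-chain β-keto acid chloride 26 (not isolated)
Conditions: 25 (1.1 equiv) added slowly to 19 (0.02 M), CH2Cl2, −40 °C → 20 °C, Ar stream; aq. NaHCO3
Reagents that add atoms: none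
Why: Proposed new method: the diene terminus C6 (future C3'), activated directly by the C5 methoxy group and vinylogously by the C3 silyloxy group, should attack one acid chloride of 19 with loss of Me3SiCl to give 26, whose remaining acid chloride (or the acylketene it may form by loss of HCl) is then attacked by the enol-ether carbon C4 (future C5'), and the closed ring tautomerises to the arene. The closest known reaction types are the Effenberger phloroglucinol synthesis from enol ethers and malonyl dichlorides and the [3+3] cyclisations of silyl dienol ethers with 1,3-dielectrophiles. Ring B is closed in a 6-(enolendo)-exo-trig mode at the acyl carbon, so that C2'–C3' and C5'–C6' are the two new bonds. No stereocentre is formed, and the (R) centre of the side chain is not at risk because no base is present. The step needs C- rather than O-acylation, attack through the diene terminus before the inner carbon, and ring closure rather than a second intermolecular acylation: the only oxygen placed for a six-membered O-closure after terminal attack is the one already methylated, the isobutyryl oxygen could close only an eight-membered ring, the terminus is the electronically preferred site of a silyl dienol ether, and slow addition of 25 to dilute 19 keeps the bimolecular path down. No Lewis acid is added, so that the five benzyl ethers survive and the ortho benzyloxy groups are not acylated by the neighbouring acid chloride.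

Step 17
Reactants: 27 trimer with ring B free and rings A and C benzylated
Product: 28 (2R)-1-[3-[(3-acetyl-2,6-dihydroxy-4-methoxy-5-methylphenyl)methyl]-5-[[2,6-dihydroxy-4-methoxy-3-methyl-5-(2-methylpropanoyl)phenyl]methyl]-2,4,6-trihydroxyphenyl]-2-methylbutan-1-one
Conditions: H2 (1 atm), 10% Pd/C, EtOAc–MeOH, rt
Reagents that add atoms: none
Why: Catalytic hydrogenolysis removes the five benzyl ethers under neutral conditions that should leave the three hydrogen-bonded aryl ketones, the diarylmethane bridges, the two methyl ethers and the (R) centre unchanged.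

Compound list
1 | 2,4,6-trihydroxytoluene | Cc1c(O)cc(O)cc1O | starting material
2 | 1-(2,4,6-trihydroxy-3-methylphenyl)ethan-1-one | Cc1c(O)c(C(C)=O)c(O)cc1O | intermediate
3 | 1-[4,6-bis(benzyloxy)-2-hydroxy-3-methylphenyl]ethan-1-one | Cc1c(O)c(C(C)=O)c(OCc2ccccc2)cc1OCc1ccccc1 | intermediate
4 | 1-[4,6-bis(benzyloxy)-2-methoxy-3-methylphenyl]ethan-1-one | Cc1c(OC)c(C(C)=O)c(OCc2ccccc2)cc1OCc1ccccc1 | intermediate
5 | 1-(4,6-dihydroxy-2-methoxy-3-methylphenyl)ethan-1-one | Cc1c(OC)c(C(C)=O)c(O)cc1O | intermediate
6 | 1-[3-[(dimethylamino)methyl]-2,4-dihydroxy-6-methoxy-5-methylphenyl]ethan-1-one | Cc1c(OC)c(C(C)=O)c(O)c(CN(C)C)c1O | intermediate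
7 | (2R)-2-methylbutanoic acid | CC[C@@H](C)C(=O)O | starting material
8 | phloroglucinol (benzene-1,3,5-triol) | Oc1cc(O)cc(O)c1 | starting material
9 | (2R)-2-methylbutanoyl chloride | CC[C@@H](C)C(=O)Cl | intermediate (not isolated)
10 | (2R)-2-methyl-1-(2,4,6-trihydroxyphenyl)butan-1-one | CC[C@@H](C)C(=O)c1c(O)cc(O)cc1O | intermediate
11 | 4-acetyl-3-hydroxy-5-methoxy-6-methyl-2-methylidenecyclohexa-3,5-dien-1-one (ring A ortho-quinone methide) | C=C1C(=O)C(C)=C(OC)C(C(C)=O)=C1O | intermediate (not isolated)
12 | (2R)-1-[3-[(3-acetyl-2,6-dihydroxy-4-methoxy-5-methylphenyl)methyl]-2,4,6-trihydroxyphenyl]-2-methylbutan-1-one | CC[C@@H](C)C(=O)c1c(O)c(Cc2c(O)c(C)c(OC)c(C(C)=O)c2O)c(O)cc1O | intermediate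
13 | (2R)-1-[3-[[3-acetyl-2,6-bis(benzyloxy)-4-methoxy-5-methylphenyl]methyl]-2,4,6-tris(benzyloxy)phenyl]-2-methylbutan-1-one | CC[C@@H](C)C(=O)c1c(OCc2ccccc2)c(Cc2c(OCc3ccccc3)c(C)c(OC)c(C(C)=O)c2OCc2ccccc2)c(OCc2ccccc2)cc1OCc1ccccc1 | intermediate
14 | (2R)-1-[3-[[3-acetyl-2,6-bis(benzyloxy)-4-methoxy-5-methylphenyl]methyl]-2,4,6-tris(benzyloxy)-5-(chloromethyl)phenyl]-2-methylbutan-1-one | CC[C@@H](C)C(=O)c1c(OCc2ccccc2)c(Cc2c(OCc3ccccc3)c(C)c(OC)c(C(C)=O)c2OCc2ccccc2)c(OCc2ccccc2)c(CCl)c1OCc1ccccc1 | intermediate
15 | diallyl malonate (bis(prop-2-en-1-yl) propanedioate) | C=CCOC(=O)CC(=O)OCC=C | starting material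
16 | sodium enolate of diallyl malonate | [Na+].C=CCOC(=O)[CH-]C(=O)OCC=C | intermediate (not isolated)
17 | diallyl 2-[[3-[[3-acetyl-2,6-bis(benzyloxy)-4-methoxy-5-methylphenyl]methyl]-2,4,6-tris(benzyloxy)-5-[(2R)-2-methylbutanoyl]phenyl]methyl]propanedioate | CC[C@@H](C)C(=O)c1c(OCc2ccccc2)c(Cc2c(OCc3ccccc3)c(C)c(OC)c(C(C)=O)c2OCc2ccccc2)c(OCc2ccccc2)c(CC(C(=O)OCC=C)C(=O)OCC=C)c1OCc1ccccc1 | intermediate
18 | 2-[[3-[[3-acetyl-2,6-bis(benzyloxy)-4-methoxy-5-methylphenyl]methyl]-2,4,6-tris(benzyloxy)-5-[(2R)-2-methylbutanoyl]phenyl]methyl]propanedioic acid | CC[C@@H](C)C(=O)c1c(OCc2ccccc2)c(Cc2c(OCc3ccccc3)c(C)c(OC)c(C(C)=O)c2OCc2ccccc2)c(OCc2ccccc2)c(CC(C(=O)O)C(=O)O)c1OCc1ccccc1 | intermediate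
19 | 2-[[3-[[3-acetyl-2,6-bis(benzyloxy)-4-methoxy-5-methylphenyl]methyl]-2,4,6-tris(benzyloxy)-5-[(2R)-2-methylbutanoyl]phenyl]methyl]propanedioyl dichloride | CC[C@@H](C)C(=O)c1c(OCc2ccccc2)c(Cc2c(OCc3ccccc3)c(C)c(OC)c(C(C)=O)c2OCc2ccccc2)c(OCc2ccccc2)c(CC(C(=O)Cl)C(=O)Cl)c1OCc1ccccc1 | intermediate (key-step precursor)
20 | but-1-yne | CCC#C | starting material
21 | N-methoxy-N,2-dimethylpropanamide | CC(C)C(=O)N(C)OC | starting material
22 | lithium but-1-yn-1-ide | [Li+].[C-]#CCC | intermediate (not isolated)
23 | 2-methylhept-4-yn-3-one | CCC#CC(=O)C(C)C | intermediate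
24 | (4E)-5-methoxy-2-methylhept-4-en-3-one | CC/C(OC)=C\C(=O)C(C)C | intermediate
25 | (3Z,5E)-5-methoxy-2-methyl-3-(trimethylsilyloxy)hepta-3,5-diene | C/C=C(OC)\C=C(/O[Si](C)(C)C)C(C)C | intermediate (key-step precursor)
26 | 2-[[3-[[3-acetyl-2,6-bis(benzyloxy)-4-methoxy-5-methylphenyl]methyl]-2,4,6-tris(benzyloxy)-5-[(2R)-2-methylbutanoyl]phenyl]methyl]-5-methoxy-4,8-dimethyl-3,7-dioxonon-5-enoyl chloride (mixture at the two transient centres and the enol ether double bond) | CC[C@@H](C)C(=O)c1c(OCc2ccccc2)c(Cc2c(OCc3ccccc3)c(C)c(OC)c(C(C)=O)c2OCc2ccccc2)c(OCc2ccccc2)c(CC(C(=O)Cl)C(=O)C(C)C(OC)=CC(=O)C(C)C)c1OCc1ccccc1 | intermediate (not isolated)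
27 | (2R)-1-[3-[[3-acetyl-2,6-bis(benzyloxy)-4-methoxy-5-methylphenyl]methyl]-2,4,6-tris(benzyloxy)-5-[[2,6-dihydroxy-4-methoxy-3-methyl-5-(2-methylpropanoyl)phenyl]methyl]phenyl]-2-methylbutan-1-one | CC[C@@H](C)C(=O)c1c(OCc2ccccc2)c(Cc2c(OCc3ccccc3)c(C)c(OC)c(C(C)=O)c2OCc2ccccc2)c(OCc2ccccc2)c(Cc2c(O)c(C)c(OC)c(C(=O)C(C)C)c2O)c1OCc1ccccc1 | intermediate (key-step product)
28 | (2R)-1-[3-[(3-acetyl-2,6-dihydroxy-4-methoxy-5-methylphenyl)methyl]-5-[[2,6-dihydroxy-4-methoxy-3-methyl-5-(2-methylpropanoyl)phenyl]methyl]-2,4,6-trihydroxyphenyl]-2-methylbutan-1-one | CC[C@@H](C)C(=O)c1c(O)c(Cc2c(O)c(C)c(OC)c(C(C)=O)c2O)c(O)c(Cc2c(O)c(C)c(OC)c(C(=O)C(C)C)c2O)c1O | target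

Total step count: 17 steps.
Longest linear sequence: 13 steps (steps 1–5, 7–12, 16, 17, from 2,4,6-trihydroxytoluene).

Steps most likely to fail

Step 16. The first acylation may go through oxygen or the inner diene carbon, the mono-acylated chain may be acylated a second time by another diene molecule instead of closing, the diene may be desilylated by the HCl released, or a benzyl ether may be lost by lactonisation onto the acid chloride. The fallback uses only known chemistry and builds ring B as a monomer by the sequence already used for ring A. It sets out from 1 and 12 and comes back at 28.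
- Friedel–Crafts acylation of 1 with 2-methylpropanoyl chloride and AlCl3 should give 2-methyl-1-(2,4,6-trihydroxy-3-methylphenyl)propan-1-one F1.
- Double benzylation (BnBr, K2CO3, acetone) should give 1-[4,6-bis(benzyloxy)-2-hydroxy-3-methylphenyl]-2-methylpropan-1-one F2.
- Methylation (MeI, K2CO3, DMF) should give 1-[4,6-bis(benzyloxy)-2-methoxy-3-methylphenyl]-2-methylpropan-1-one F3.
- Hydrogenolysis (H2, Pd/C) should give 1-(4,6-dihydroxy-2-methoxy-3-methylphenyl)-2-methylpropan-1-one F4.
- Mannich reaction (CH2O, Me2NH, EtOH) should give 1-[3-[(dimethylamino)methyl]-2,4-dihydroxy-6-methoxy-5-methylphenyl]-2-methylpropan-1-one F5.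
- Heating F5 with 12 in 1,4-dioxane at 100 °C should expel dimethylamine and alkylate C5 of ring C, the only free position of 12, to give 28 directly.

Step 15. Proton removal may occur at the isopropyl methine instead of C6, giving the cross-substituted diene, or the silyl dienol ether may hydrolyse during isolation. The fallback fixes the site of enolate formation by a carbon–halogen bond. It sets out from 24 and comes back at 25.
- Wohl–Ziegler bromination of the C6 methylene (NBS, AIBN, PhCF3, reflux), as practised on 3-methoxycrotonates, should give (4E)-6-bromo-5-methoxy-2-methylhept-4-en-3-one F6.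
- Reductive silylation with Zn dust and TMSCl (Et2O–MeCN, rt) should form the zinc dienolate only at the C–Br site and silylate it on oxygen to give 25.

Step 9. The acid generated during chloromethylation may strip benzyl ethers that flank the ketones, or substitution at the crowded C5 may stall. The fallback introduces the carbon while the phenols are still free and uses no acid on the benzylated material. It sets out from 12 and comes back at 14.
- Vilsmeier–Haack formylation (POCl3, DMF, EtOAc, rt; aqueous hydrolysis) at the only free ring carbon should give 3-[(3-acetyl-2,6-dihydroxy-4-methoxy-5-methylphenyl)methyl]-2,4,6-trihydroxy-5-[(2R)-2-methylbutanoyl]benzaldehyde F7.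
- Fivefold benzylation (BnBr, K2CO3, DMF, 45 °C) should give 3-[[3-acetyl-2,6-bis(benzyloxy)-4-methoxy-5-methylphenyl]methyl]-2,4,6-tris(benzyloxy)-5-[(2R)-2-methylbutanoyl]benzaldehyde F8.
- NaBH4 (THF–MeOH, −20 °C) should reduce only the aldehyde, the two hindered aryl ketones being much slower, to give (2R)-1-[3-[[3-acetyl-2,6-bis(benzyloxy)-4-methoxy-5-methylphenyl]methyl]-2,4,6-tris(benzyloxy)-5-(hydroxymethyl)phenyl]-2-methylbutan-1-one F9.
- MsCl, Et3N and LiCl (CH2Cl2, 0 °C) should convert the electron-rich benzylic alcohol into chloride 14.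

Further compounds
F1 | step 16 | 2-methyl-1-(2,4,6-trihydroxy-3-methylphenyl)propan-1-one | Cc1c(O)c(C(=O)C(C)C)c(O)cc1O
F2 | step 16 | 1-[4,6-bis(benzyloxy)-2-hydroxy-3-methylphenyl]-2-methylpropan-1-one | Cc1c(O)c(C(=O)C(C)C)c(OCc2ccccc2)cc1OCc1ccccc1
F3 | step 16 | 1-[4,6-bis(benzyloxy)-2-methoxy-3-methylphenyl]-2-methylpropan-1-one | Cc1c(OC)c(C(=O)C(C)C)c(OCc2ccccc2)cc1OCc1ccccc1
F4 | step 16 | 1-(4,6-dihydroxy-2-methoxy-3-methylphenyl)-2-methylpropan-1-one | Cc1c(OC)c(C(=O)C(C)C)c(O)cc1O
F5 | step 16 | 1-[3-[(dimethylamino)methyl]-2,4-dihydroxy-6-methoxy-5-methylphenyl]-2-methylpropan-1-one | Cc1c(OC)c(C(=O)C(C)C)c(O)c(CN(C)C)c1O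
F6 | step 15 | (4E)-6-bromo-5-methoxy-2-methylhept-4-en-3-one | CC(Br)/C(OC)=C\C(=O)C(C)C
F7 | step 9 | 3-[(3-acetyl-2,6-dihydroxy-4-methoxy-5-methylphenyl)methyl]-2,4,6-trihydroxy-5-[(2R)-2-methylbutanoyl]benzaldehyde | CC[C@@H](C)C(=O)c1c(O)c(Cc2c(O)c(C)c(OC)c(C(C)=O)c2O)c(O)c(C=O)c1O
F8 | step 9 | 3-[[3-acetyl-2,6-bis(benzyloxy)-4-methoxy-5-methylphenyl]methyl]-2,4,6-tris(benzyloxy)-5-[(2R)-2-methylbutanoyl]benzaldehyde | CC[C@@H](C)C(=O)c1c(OCc2ccccc2)c(Cc2c(OCc3ccccc3)c(C)c(OC)c(C(C)=O)c2OCc2ccccc2)c(OCc2ccccc2)c(C=O)c1OCc1ccccc1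
F9 | step 9 | (2R)-1-[3-[[3-acetyl-2,6-bis(benzyloxy)-4-methoxy-5-methylphenyl]methyl]-2,4,6-tris(benzyloxy)-5-(hydroxymethyl)phenyl]-2-methylbutan-1-one | CC[C@@H](C)C(=O)c1c(OCc2ccccc2)c(Cc2c(OCc3ccccc3)c(C)c(OC)c(C(C)=O)c2OCc2ccccc2)c(OCc2ccccc2)c(CO)c1OCc1ccccc1
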